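**Plan**

- Retrosynthesis: with the hydroxyquinone masked as a 1,2,4-trimethoxynaphthalene, the two bonds holding the resorcinol ring are cut together, the one to the diaryl ketone carbon and the one to the CH2 group of the pyranone.
- Enabling feature: these bonds start from neighbouring carbons of the resorcinol ring, so the ring lies between a C=O and a CH2 that carries the 4-hydroxy-2-pyranone. That is the imprint of an aryne inserted into the C(=O)–CH2 bond of an aroylmethyl pyranone, and the ketone (crowded by CH3 and OH on the naphthalene side, OH and CH2 on the other) need not be made by acylation.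
- Forward order: the future quinone ring is closed first by Friedel–Crafts cyclisation onto a purchased bromoanisole and oxidised; the pyranone and resorcinol rings are purchased. The pyranone methyl group is joined to the naphthaldehyde, the aryne insertion unites the three parts, and quinone formation and ether cleavage finish.
- Stereochemistry: the target has no stereocentre and no configured double bond; the hindered benzophenone axis is not treated as a stereo element.

Key step: step 12

Remark: the hydroxyquinone ring is treated throughout as the 2-hydroxy-1,4-dione tautomer, and the one racemic carbinol on the way is oxidised to a ketone, so no stereochemistry has to be controlled.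

**Route**

Step 1
Reactants: 1 2-bromo-3-methylanisole; 2 succinic anhydride
Product: 3 4-(3-bromo-4-methoxy-2-methylphenyl)-4-oxobutanoic acid
Conditions: AlCl3 (2.2 equiv), CH2Cl2, 0 °C to rt; aq. HCl
Reagents that add atoms: none
Why: Friedel–Crafts acylation in which the methoxy group, the strongest donor on the ring, sends the acylium complex to its para position, which is also ortho to the methyl group, as in the acylation of 3-methylanisole.

Step 2
Reactants: 3 4-(3-bromo-4-methoxy-2-methylphenyl)-4-oxobutanoic acid
Product: 4 4-(3-bromo-4-methoxy-2-methylphenyl)butanoic acid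
Conditions: Et3SiH (2.5 equiv), CF3CO2H, rt to 50 °C
Reagents that add atoms: none
Why: Ionic hydrogenation, in which the protonated aryl ketone gives a benzylic cation stabilised by the para-methoxy group that triethylsilane reduces twice to the methylene while the aryl bromide and the acid stay untouched.

Step 3
Reactants: 4 4-(3-bromo-4-methoxy-2-methylphenyl)butanoic acid
Product: 5 6-bromo-7-methoxy-5-methyl-3,4-dihydronaphthalen-1(2H)-one
Conditions: P2O5 in CH3SO3H (1:10 by weight), rt to 50 °C
Reagents that add atoms: none
Why: Intramolecular Friedel–Crafts acylation, in which the acylium ion closes the six-membered ring onto the only free position ortho to the side chain (para to bromine), the standard way to 7-methoxy-1-tetralones.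

Step 4
Reactants: 5 6-bromo-7-methoxy-5-methyl-3,4-dihydronaphthalen-1(2H)-one
Product: 6 6-bromo-2-hydroxy-7-methoxy-5-methylnaphthalene-1,4-dione
Conditions: KOtBu, O2 (1 atm), tBuOH, rt; aq. HCl
Reagents that add atoms: dioxygen O=O
Why: Base-mediated autoxidation of a 1-tetralone, in which the enolate is oxygenated at C2, the resulting 1,2-dione enolises and is oxygenated again at the benzylic C4, and loss of water leaves the stabilised anion of the 2-hydroxy-1,4-naphthoquinone, the known route from tetralones to lawsone-type quinones.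

Step 5
Reactants: 6 6-bromo-2-hydroxy-7-methoxy-5-methylnaphthalene-1,4-dione
Product: 8 6-bromo-1,2,4,7-tetramethoxy-5-methylnaphthalene, via triol 7 (not isolated)
Conditions: Na2S2O4, Bu4NBr (cat.), THF–H2O, rt, under N2; then aq. KOH, Me2SO4, rt
Reagents that add atoms: dimethyl sulfate COS(=O)(=O)OC
Why: Reductive methylation, in which dithionite reduces the quinone to the air-sensitive triol 7 and dimethyl sulfate methylates its three phenoxides in the same flask under phase-transfer conditions, the usual way to mask a hydroxynaphthoquinone as a 1,2,4-trimethoxynaphthalene that tolerates organolithium reagents.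

Step 6
Reactants: 8 6-bromo-1,2,4,7-tetramethoxy-5-methylnaphthalene
Product: 10 3,5,6,8-tetramethoxy-1-methylnaphthalene-2-carbaldehyde, via aryllithium 9 (not isolated)
Conditions: n-BuLi, THF, −78 °C; DMF, −78 °C to rt; aq. NH4Cl
Reagents that add atoms: N,N-dimethylformamide CN(C)C=O
Why: Bromine–lithium exchange followed by Bouveault formylation, in which exchange at −78 °C outruns any deprotonation and the di-ortho-substituted aryllithium 9 is captured by the small electrophile DMF.

Step 7
Reactants: 11 4-hydroxy-6-methyl-2H-pyran-2-one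
Product: 12 4-(benzyloxy)-6-methyl-2H-pyran-2-one
Conditions: BnBr, K2CO3, DMF, rt
Reagents that add atoms: benzyl bromide BrCc1ccccc1
Why: Williamson-type O-alkylation, in which the potassium salt of the vinylogous acid reacts in DMF with benzyl bromide mainly at the 4-oxygen to give the vinylogous benzyl ester.

Step 8
Reactants: 12 4-(benzyloxy)-6-methyl-2H-pyran-2-one; 10 3,5,6,8-tetramethoxy-1-methylnaphthalene-2-carbaldehyde
Product: 14 racemic 4-(benzyloxy)-6-[2-hydroxy-2-(3,5,6,8-tetramethoxy-1-methylnaphthalen-2-yl)ethyl]-2H-pyran-2-one, via lithiated pyranone 13 (not isolated)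
Conditions: LiN(iPr)2, THF, −78 °C; then 10, −78 °C; aq. NH4Cl
Reagents that add atoms: none
Why: Lateral lithiation and aldol addition, in which LiN(iPr)2 deprotonates the 6-methyl group to the delocalised anion 13 that adds through its exocyclic carbon to the aldehyde, as established for 4-methoxy-6-methyl-2-pyranone, and the carbinol centre so formed is racemic and disappears in step 9.

Step 9
Reactants: 14 racemic 4-(benzyloxy)-6-[2-hydroxy-2-(3,5,6,8-tetramethoxy-1-methylnaphthalen-2-yl)ethyl]-2H-pyran-2-one
Product: 15 4-(benzyloxy)-6-[2-oxo-2-(3,5,6,8-tetramethoxy-1-methylnaphthalen-2-yl)ethyl]-2H-pyran-2-one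
Conditions: Dess–Martin periodinane, NaHCO3, CH2Cl2, 0 °C to rt
Reagents that add atoms: none
Why: Dess–Martin oxidation, which turns the secondary benzylic alcohol into the ketone under buffered, near-neutral conditions that avoid dehydration to the styrylpyranone.

Step 10
Reactants: 16 3,5-bis(benzyloxy)phenol
Product: 17 3,5-bis(benzyloxy)-2-bromophenol
Conditions: NBS, CH2Cl2, −78 °C
Reagents that add atoms: N-bromosuccinimide O=C1CCC(=O)N1Br
Why: Electrophilic aromatic bromination, in which NBS at low temperature in CH2Cl2 delivers bromine to the position ortho to the free hydroxyl group and para to a benzyloxy group, the selectivity relied on for 3,5-dialkoxyphenols, with any isomer brominated between the two ethers removed by chromatography.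

Step 11
Reactants: 17 3,5-bis(benzyloxy)-2-bromophenol
Product: 20 3,5-bis(benzyloxy)-2-(trimethylsilyl)phenyl trifluoromethanesulfonate, via silyl ether 18 (not isolated), via lithium phenoxide 19 (not isolated)
Conditions: (Me3Si)2NH, THF, 70 °C, evaporate; n-BuLi, THF, −78 °C; Tf2O, −78 °C to rt
Reagents that add atoms: hexamethyldisilazane C[Si](C)(C)N[Si](C)(C)C; trifluoromethanesulfonic anhydride O=S(=O)(OS(=O)(=O)C(F)(F)F)C(F)(F)F
Why: O-Silylation followed by bromine–lithium exchange, anionic 1,3-migration of silicon from oxygen to carbon (retro-Brook rearrangement) and O-triflation of the phenoxide 19, the standard one-flask route from ortho-bromophenols to 2-(trimethylsilyl)aryl triflates, with exchange at −78 °C faster than benzylic deprotonation of the ethers.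

Step 12
Reactants: 15 4-(benzyloxy)-6-[2-oxo-2-(3,5,6,8-tetramethoxy-1-methylnaphthalen-2-yl)ethyl]-2H-pyran-2-one; 20 3,5-bis(benzyloxy)-2-(trimethylsilyl)phenyl trifluoromethanesulfonate
Product: 23 4-(benzyloxy)-6-{[3,5-bis(benzyloxy)-2-(3,5,6,8-tetramethoxy-1-methylnaphthalene-2-carbonyl)phenyl]methyl}-2H-pyran-2-one, via aryne 21 (not isolated), via benzocyclobutenoxide 22 (not isolated)
Conditions: CsF (3 equiv), CH3CN, 80 °C; 15 in slight excess over 20
Reagents that add atoms: none
Why: Proposed new method: fluoride removes the silyl group of 20 and triflate leaves to give aryne 21, and the enolate of 15, whose CH2 is acidified by the ketone and through the ring by the lactone carbonyl, adds through carbon to the aryne carbon that is remote from the neighbouring benzyloxy group. The aryl anion left beside that benzyloxy group attacks the ketone in a 4-exo-trig closure to the cesium alkoxide 22, and the strained four-membered ring reopens by C–C cleavage to a benzylic anion delocalised into the pyranone, which is protonated, so that the arene ends up between the C=O and the CH2 and the crowded diaryl ketone arises by an intramolecular acyl shift. The closest known reaction is the CsF-triggered acyl-alkylation of arynes from 2-(trimethylsilyl)aryl triflates with beta-ketoesters, 3,5-dialkoxybenzynes included; new here is the vinylogous beta-ketoester, an aroylmethyl 4-alkoxy-2-pyranone whose aroyl group carries two ortho substituents. No ring of the target closes and no lasting stereocentre forms, since the only ring made is the transient cyclobutene ring of 22 and its two stereocentres vanish on ring opening. The step needs regioselective addition to the unsymmetrical aryne, which the inductive and distorting effect of the adjacent benzyloxy group secures, and C-arylation in preference to O-arylation or to [4+2] addition of the aryne to the pyranone diene, which the high nucleophilicity of the enolate carbon and the use of 20 as the limiting component should favour.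

Step 13
Reactants: 23 4-(benzyloxy)-6-{[3,5-bis(benzyloxy)-2-(3,5,6,8-tetramethoxy-1-methylnaphthalene-2-carbonyl)phenyl]methyl}-2H-pyran-2-one
Product: 24 6-{2,4-bis(benzyloxy)-6-[(4-(benzyloxy)-2-oxo-2H-pyran-6-yl)methyl]benzoyl}-2,7-dimethoxy-5-methylnaphthalene-1,4-dione
Conditions: (NH4)2Ce(NO3)6, CH3CN–H2O, 0 °C
Reagents that add atoms: water O
Why: Oxidative demethylation by tetravalent cerium, in which the 1,2,4-trimethoxy ring, the most electron-rich part of the molecule, is oxidised to the 2-methoxy-1,4-quinone with water supplying both carbonyl oxygens, while the acyl-deactivated benzyloxy ring, the pyranone and the 7-methoxy group are not attacked.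

Step 14
Reactants: 24 6-{2,4-bis(benzyloxy)-6-[(4-(benzyloxy)-2-oxo-2H-pyran-6-yl)methyl]benzoyl}-2,7-dimethoxy-5-methylnaphthalene-1,4-dione
Product: 25 6-{2,4-dihydroxy-6-[(4-hydroxy-2-oxo-2H-pyran-6-yl)methyl]benzoyl}-2,7-dihydroxy-5-methylnaphthalene-1,4-dione (CNP0141484.0)
Conditions: BBr3 (excess), CH2Cl2, −78 to 0 °C; then H2O
Reagents that add atoms: none
Why: Lewis acid ether cleavage, in which BBr3 removes the three benzyl groups, the methyl ether ortho to the diaryl ketone (chelation-assisted) and the methyl group of the vinylogous ester in the quinone ring, and hydrolysis of the borates on aqueous work-up frees the five hydroxyl groups while ketone, quinone and pyranone are inert to the reagent.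

**Compound list**

1 | 2-bromo-3-methylanisole (2-bromo-1-methoxy-3-methylbenzene) | COc1cccc(C)c1Br | starting material
2 | succinic anhydride | O=C1CCC(=O)O1 | starting material
3 | 4-(3-bromo-4-methoxy-2-methylphenyl)-4-oxobutanoic acid | COc1ccc(C(=O)CCC(=O)O)c(C)c1Br | intermediate
4 | 4-(3-bromo-4-methoxy-2-methylphenyl)butanoic acid | COc1ccc(CCCC(=O)O)c(C)c1Br | intermediate
5 | 6-bromo-7-methoxy-5-methyl-3,4-dihydronaphthalen-1(2H)-one | COc1cc2c(c(C)c1Br)CCCC2=O | intermediate
6 | 6-bromo-2-hydroxy-7-methoxy-5-methylnaphthalene-1,4-dione | COc1cc2c(c(C)c1Br)C(=O)C=C(O)C2=O | intermediate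
7 | 6-bromo-7-methoxy-5-methylnaphthalene-1,2,4-triol (formed in the flask) | COc1cc2c(O)c(O)cc(O)c2c(C)c1Br | intermediate
8 | 6-bromo-1,2,4,7-tetramethoxy-5-methylnaphthalene | COc1cc2c(OC)c(OC)cc(OC)c2c(C)c1Br | intermediate
9 | (3,5,6,8-tetramethoxy-1-methylnaphthalen-2-yl)lithium (formed in the flask) | [Li]c1c(OC)cc2c(OC)c(OC)cc(OC)c2c1C | intermediate
10 | 3,5,6,8-tetramethoxy-1-methylnaphthalene-2-carbaldehyde | COc1cc2c(OC)c(OC)cc(OC)c2c(C)c1C=O | intermediate
11 | 4-hydroxy-6-methyl-2H-pyran-2-one | Cc1cc(O)cc(=O)o1 | starting material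
12 | 4-(benzyloxy)-6-methyl-2H-pyran-2-one | Cc1cc(OCc2ccccc2)cc(=O)o1 | intermediate
13 | [4-(benzyloxy)-2-oxo-2H-pyran-6-yl]methyllithium (formed in the flask) | [Li]Cc1cc(OCc2ccccc2)cc(=O)o1 | intermediate
14 | 4-(benzyloxy)-6-[2-hydroxy-2-(3,5,6,8-tetramethoxy-1-methylnaphthalen-2-yl)ethyl]-2H-pyran-2-one, racemic | COc1cc2c(OC)c(OC)cc(OC)c2c(C)c1C(O)Cc1cc(OCc2ccccc2)cc(=O)o1 | intermediate
15 | 4-(benzyloxy)-6-[2-oxo-2-(3,5,6,8-tetramethoxy-1-methylnaphthalen-2-yl)ethyl]-2H-pyran-2-one | COc1cc2c(OC)c(OC)cc(OC)c2c(C)c1C(=O)Cc1cc(OCc2ccccc2)cc(=O)o1 | intermediate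
16 | 3,5-bis(benzyloxy)phenol | Oc1cc(OCc2ccccc2)cc(OCc2ccccc2)c1 | starting material
17 | 3,5-bis(benzyloxy)-2-bromophenol | Oc1cc(OCc2ccccc2)cc(OCc2ccccc2)c1Br | intermediate
18 | [3,5-bis(benzyloxy)-2-bromophenoxy]trimethylsilane (formed in the flask) | C[Si](C)(C)Oc1cc(OCc2ccccc2)cc(OCc2ccccc2)c1Br | intermediate
19 | lithium 3,5-bis(benzyloxy)-2-(trimethylsilyl)phenoxide (formed in the flask) | [Li+].[O-]c1cc(OCc2ccccc2)cc(OCc2ccccc2)c1[Si](C)(C)C | intermediate
20 | 3,5-bis(benzyloxy)-2-(trimethylsilyl)phenyl trifluoromethanesulfonate | C[Si](C)(C)c1c(OCc2ccccc2)cc(OCc2ccccc2)cc1OS(=O)(=O)C(F)(F)F | intermediate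
21 | 3,5-bis(benzyloxy)benzyne (1,2-didehydro-3,5-bis(benzyloxy)benzene, formed in the flask) | C1#CC(OCc2ccccc2)=CC(OCc2ccccc2)=C1 | intermediate
22 | cesium 3,5-bis(benzyloxy)-8-[4-(benzyloxy)-2-oxo-2H-pyran-6-yl]-7-(3,5,6,8-tetramethoxy-1-methylnaphthalen-2-yl)bicyclo[4.2.0]octa-1,3,5-trien-7-olate (transient, diastereomer mixture, formed in the flask) | [Cs+].[O-]C1(c2c(C)c3c(OC)cc(OC)c(OC)c3cc2OC)C(c2cc(OCc3ccccc3)cc(=O)o2)c2cc(OCc3ccccc3)cc(OCc3ccccc3)c12 | intermediate
23 | 4-(benzyloxy)-6-{[3,5-bis(benzyloxy)-2-(3,5,6,8-tetramethoxy-1-methylnaphthalene-2-carbonyl)phenyl]methyl}-2H-pyran-2-one | COc1cc2c(OC)c(OC)cc(OC)c2c(C)c1C(=O)c1c(OCc2ccccc2)cc(OCc2ccccc2)cc1Cc1cc(OCc2ccccc2)cc(=O)o1 | intermediate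
24 | 6-{2,4-bis(benzyloxy)-6-[(4-(benzyloxy)-2-oxo-2H-pyran-6-yl)methyl]benzoyl}-2,7-dimethoxy-5-methylnaphthalene-1,4-dione | COC1=CC(=O)c2c(C)c(C(=O)c3c(OCc4ccccc4)cc(OCc4ccccc4)cc3Cc3cc(OCc4ccccc4)cc(=O)o3)c(OC)cc2C1=O | intermediate
25 | 6-{2,4-dihydroxy-6-[(4-hydroxy-2-oxo-2H-pyran-6-yl)methyl]benzoyl}-2,7-dihydroxy-5-methylnaphthalene-1,4-dione (CNP0141484.0) | Cc1c(C(=O)c2c(O)cc(O)cc2Cc2cc(O)cc(=O)o2)c(O)cc2c1C(=O)C=C(O)C2=O | target

**Step count and risks**

Total step count: 14. Longest linear sequence: 11 steps (steps 1 to 6, 8, 9, 12, 13, 14) from 2-bromo-3-methylanisole.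

Steps most likely to fail:

1. Step 12 (aryne insertion, proposed new method).
   - What may go wrong: the aryl anion may be protonated before it reaches the hindered ketone, which gives plain alpha-arylation without acyl transfer. The enolate may be arylated at oxygen. The aryne may be consumed by [4+2] addition to the pyranone diene with loss of CO2.
   - Fallback (known chemistry): it sets out from aldehyde 10 and returns to the route at 23.
   - Aldol addition of the lithium enolate of methyl acetate (LiN(iPr)2, THF, −78 °C) to 10 would give methyl 3-hydroxy-3-(3,5,6,8-tetramethoxy-1-methylnaphthalen-2-yl)propanoate F1. Dess–Martin oxidation would then give the beta-ketoester methyl 3-oxo-3-(3,5,6,8-tetramethoxy-1-methylnaphthalen-2-yl)propanoate F2.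
   - This beta-ketoester is a substrate of the established aryne acyl-alkylation. With 20 and CsF in CH3CN at 80 °C it should give methyl 2-[3,5-bis(benzyloxy)-2-(3,5,6,8-tetramethoxy-1-methylnaphthalene-2-carbonyl)phenyl]acetate F3.
   - Claisen condensation of that ester with the dianion of methyl acetoacetate (NaH, then n-BuLi, THF, 0 °C) would give methyl 6-[3,5-bis(benzyloxy)-2-(3,5,6,8-tetramethoxy-1-methylnaphthalene-2-carbonyl)phenyl]-3,5-dioxohexanoate F4.
   - DBU in hot toluene would lactonise it to 6-{[3,5-bis(benzyloxy)-2-(3,5,6,8-tetramethoxy-1-methylnaphthalene-2-carbonyl)phenyl]methyl}-4-hydroxy-2H-pyran-2-one F5. O-Benzylation (BnBr, K2CO3, DMF) leads back to 23.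

2. Step 14 (global ether cleavage with BBr3).
   - What may go wrong: the freed resorcinol ring may be re-benzylated by the benzyl bromide formed in the flask (Friedel–Crafts alkylation), the two methyl ethers may be cleaved incompletely, or the pyranone may open in the acidic work-up.
   - Fallback: it sets out from 24 and returns at 25.
   - Hydrogenolysis (H2, Pd/C, EtOAc–THF, rt; the quinone is reduced to the hydroquinone and reoxidised by air on work-up) removes the three benzyl groups as toluene. It would give 6-{2,4-dihydroxy-6-[(4-hydroxy-2-oxo-2H-pyran-6-yl)methyl]benzoyl}-2,7-dimethoxy-5-methylnaphthalene-1,4-dione F6.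
   - BBr3 in CH2Cl2 then only has to cleave the two methyl ethers, with no benzyl electrophile present, to reach 25.

3. Step 8 (lateral lithiation of the benzyloxypyranone and aldol addition).
   - What may go wrong: lithiation may occur on the ring (C3 or C5) or at the benzylic position of the ether, addition to the di-ortho-substituted aldehyde may be slow, and the adduct may undergo retro-aldol cleavage or dehydration during work-up.
   - Fallback: it sets out from the unprotected pyranone 11 and aldehyde 10 and returns at 14.
   - The dianion of 11 (LiN(iPr)2, 2.2 equiv, THF, −78 to 0 °C) has its ring positions blocked by the enolate and adds through the 6-methyl carbon to 10. It would give racemic 4-hydroxy-6-[2-hydroxy-2-(3,5,6,8-tetramethoxy-1-methylnaphthalen-2-yl)ethyl]-2H-pyran-2-one F7.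
   - Selective benzylation of the acidic 4-hydroxyl group (BnBr, K2CO3, DMF), which leaves the secondary alcohol untouched, then gives 14.

**Further compounds**

F1 | step 12 | methyl 3-hydroxy-3-(3,5,6,8-tetramethoxy-1-methylnaphthalen-2-yl)propanoate, racemic | COc1cc2c(OC)c(OC)cc(OC)c2c(C)c1C(O)CC(=O)OC
F2 | step 12 | methyl 3-oxo-3-(3,5,6,8-tetramethoxy-1-methylnaphthalen-2-yl)propanoate | COc1cc2c(OC)c(OC)cc(OC)c2c(C)c1C(=O)CC(=O)OC
F3 | step 12 | methyl 2-[3,5-bis(benzyloxy)-2-(3,5,6,8-tetramethoxy-1-methylnaphthalene-2-carbonyl)phenyl]acetate | COc1cc2c(OC)c(OC)cc(OC)c2c(C)c1C(=O)c1c(OCc2ccccc2)cc(OCc2ccccc2)cc1CC(=O)OC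
F4 | step 12 | methyl 6-[3,5-bis(benzyloxy)-2-(3,5,6,8-tetramethoxy-1-methylnaphthalene-2-carbonyl)phenyl]-3,5-dioxohexanoate | COc1cc2c(OC)c(OC)cc(OC)c2c(C)c1C(=O)c1c(OCc2ccccc2)cc(OCc2ccccc2)cc1CC(=O)CC(=O)CC(=O)OC
F5 | step 12 | 6-{[3,5-bis(benzyloxy)-2-(3,5,6,8-tetramethoxy-1-methylnaphthalene-2-carbonyl)phenyl]methyl}-4-hydroxy-2H-pyran-2-one | COc1cc2c(OC)c(OC)cc(OC)c2c(C)c1C(=O)c1c(OCc2ccccc2)cc(OCc2ccccc2)cc1Cc1cc(O)cc(=O)o1
F6 | step 14 | 6-{2,4-dihydroxy-6-[(4-hydroxy-2-oxo-2H-pyran-6-yl)methyl]benzoyl}-2,7-dimethoxy-5-methylnaphthalene-1,4-dione | COC1=CC(=O)c2c(C)c(C(=O)c3c(O)cc(O)cc3Cc3cc(O)cc(=O)o3)c(OC)cc2C1=O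
F7 | step 8 | 4-hydroxy-6-[2-hydroxy-2-(3,5,6,8-tetramethoxy-1-methylnaphthalen-2-yl)ethyl]-2H-pyran-2-one, racemic | COc1cc2c(OC)c(OC)cc(OC)c2c(C)c1C(O)Cc1cc(O)cc(=O)o1
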